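## The problem

The target 44 is a spiro[4.5]decane. Ring A (C1–C4 plus the spiro atom C5) is a cyclopentane with a secondary hydroxyl at C1 and a 1‑hydroxy‑trienyl side chain at C2. Ring B (C5–C10) carries a 3‑hydroxypropyl chain at C6, an exocyclic tetrasubstituted enal at C7 (its outer carbon, called Cα here, bears the methyl and the formyl group) and a tertiary methyl carbinol at C10. Five stereocentres (1S,2S,5S,6R,10S) must be set, and the hard one is the quaternary C5, bonded to the fully substituted C10 on one side and to the stereocentre C6 on the other. C6 is the only centre that can be installed by catalyst control on a simple precursor. Once it is in place, a six‑membered closure of ring B can pass its information to C5 and C10, and the C10 hydroxyl can then steer reagents to one face of ring A to fix the trans pair C1/C2. Three alkene geometries also count, the most demanding being C7=Cα, whose carbonyl carbon must lie cis to C6. The molecule is fragile: the enal is open to γ‑deprotonation, geometric isomerisation and nucleophiles; C6–H is allylic and γ to the carbonyl; the C10 hydroxyl is β to any carbonyl at C1 (retro‑aldol) and tertiary (elimination); the side chain is a triene with a free allylic alcohol. The enabling feature is the pattern of C7=Cα: C8 and the methyl are cis, C6 and the carbonyl carbon are cis, which is what results when a carbon nucleophile (C8) and a methyl electrophile add to the same side of a C6–C7≡Cα–CO2Me alkynoate.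

## Retrosynthesis

**End game (44 back to 41).** No skeletal bond is cut. The enal is unmasked last: 44 comes from its silyl ether 43, 43 from allylic alcohol 42, and 42 from the methyl ester/pivalate 41. A tetrasubstituted acrylate is inert to the organometallic steps, whereas an enal would not be. The pivalate on the C6 arm is chosen because the hydride that reduces the ester also removes it, so only the side‑chain silyl ether needs its own deprotection. The forward steps must tell an allylic from a saturated primary alcohol and must not isomerise the enal.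

**41 to epoxide 27 and alkenyl iodide 37.** The bond between C2 and the side chain is cut. Anti opening of a cis‑epoxide by an alkenyl nucleophile makes this bond and the trans C1‑hydroxyl/C2 relationship in one step, and C1 is neopentyl, so attack can only occur at C2. The neighbouring options (α‑alkenylation of a C1 ketone, or olefination of a C2 acyl group) would leave C2 epimerisable or the trisubstituted alkene geometry open. The precursor loses the whole side chain and all three of its alkenes.

**Side chain 37 to 36, 34, then 30 and 33.** The C–I bond of 36 is traced to a hydroxyl‑directed trans‑hydrometalation of the propargylic alcohol 34, which fixes the geometry that places ring and diene chain cis. The diene of 34 is cut between the methylidene carbon and the E‑alkene: an alkenyl triflate 30 from ketone 28 and a boron‑masked enyne 33 from 31 and 32. A Wittig‑type construction of the diene would give E/Z mixtures. Each piece is one step from a commercial compound.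

**Epoxide 27 to alkene 26, then to ketone 21 via 24 and 22.** The epoxide oxygen must sit on the ring A face on which C10 lies, so the free C10 hydroxyl of 26 is used to deliver it. The C1=C2 alkene is taken back to the C1 ketone through enol triflate 24. Because C5 is quaternary, the ketone can only enolise towards C2. The tertiary alcohol has to be masked (22) while base is present, to block retro‑aldol cleavage.

**Ketol 21 to bromo diketone 19, then to 17.** The C5–C10 bond is cut as an aldol bond; this is the ring B closure. A plain base‑ or acid‑mediated aldol of the free diketone was rejected: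
- the C9 enolate of the methyl ketone can attack C1 to give a fused six‑membered ketol that dehydrates irreversibly;
- strong base endangers C6–H.

The enolate is therefore generated only at C5, under neutral conditions, by one‑electron reduction of a C5–Br bond. The bromide comes from the C1=C5 silyl enol ether of 17, which also serves as the ketone protecting group in the earlier steps. The closure must set C5 and C10 relative to C6.

**17 to alkynoate 12, Grignard reagent 14 (from bromide 13) and a methyl electrophile.** This is the key disconnection: C7–C8 and Cα–CH3 are cut together. The alternative of olefinating a C7 ketone would have to make a tetrasubstituted alkene next to a stereocentre with no control of geometry. Here geometry follows from syn addition and retention. The precursor 12 has no ring B carbons beyond C7 and one stereocentre.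

**12 to 10, 9, 8, then enone 6 and alkyne 7.** The ester carbon is removed (acetylide carboxylation), the enol ether is taken back to the ketone, and the C6–C7 bond is cut as a catalytic asymmetric conjugate alkynylation of the exocyclic enone 6. This sets C6, the only centre that needs external control. Adding the three‑carbon arm to an enynone instead would risk 1,6‑addition.

**6 to aldehyde 3 and enamine 4; 3 to 2 and diol 1.** An enamine aldol condensation and two functional‑group steps lead back to commercial materials.

## Roads not taken

**Alternative 1:** The C1–C5 and O–C10 bonds are cut together, so that ring A and a temporary isoxazoline form in one intramolecular cycloaddition.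
- Forward step: the nitrile oxide A1, generated at the end of a three‑carbon tether on C5 and held by a magnesium alkoxide at C6, adds across a tetrasubstituted C5=C10 alkene of a preformed ring B to give the spiro‑fused isoxazoline A2. Later N–O cleavage would reveal the C1 carbonyl and the C10 hydroxyl.
- Merits: C5 and C10 are formed suprafacially in one concerted step. Their relative configuration is fixed by mechanism and their relation to C6 by the directing alkoxide. This is more secure than the facial selectivity of the ring closure in step 10.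
- Weak points: A2 has an oxygen at C6 where a carbon chain is needed and plain methylenes at C7–C9. The hydroxypropyl group with its configuration and the tetrasubstituted enal would have to be built afterwards on a hindered ring, most plausibly by olefination at C7 with no control of geometry.
- Comparison: the chosen plan has a less certain C5–C10 closure. Against that it fixes the alkene geometry by a stereospecific addition, has the C6 arm in place before ring B closes, and needs fewer steps after the key event.

**Alternative 2:** Ring B is closed by cutting C6–C7 and the adjoining bond of the future C6 arm (a de Mayo sequence).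
- Forward step: on irradiation a dioxinone C=C adds across a vinyl group on C5 to give the cyclobutane photoadduct A3. Retro‑aldol fragmentation would then leave a carbonyl at C7 and a three‑carbon acid arm on C6.
- Merits: two C–C bonds and ring B in one photochemical step, direct delivery of the full C6 arm, and tolerance of the crowded C5/C10 region. On convergence at ring B it is at least the equal of the chosen plan.
- Weak points: the hardest bond, C5–C10, and both its stereocentres must be made beforehand by other means. C6 is set only by the facial preference of the cycloaddition relative to the two ring A branches on C5. The C7 carbonyl must finally be olefinated next to an epimerisable C6 with no handle on geometry.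
- Comparison: the chosen plan sets C6 by catalyst control and the alkene geometry by syn addition. It pays with a longer sequence from ring B closure to the ring A functions.

**Alternative 3:** The C4–C5 bond is cut: ring A arises by semipinacol ring expansion.
- Forward step: a Lewis acid opens a C5–C10 epoxide at C5 and a cyclobutane methylene migrates anti to the leaving oxygen, giving the spiro hydroxy ketone A4 with the C1 carbonyl, the quaternary C5 and the free C10 hydroxyl.
- Merits: the 1,2‑shift is stereospecific, so this is the most reliable of the four plans for the C5/C10 relationship. The isopropenyl group of A4 also suggests a terpene chiral‑pool start. In both respects it is better than the chosen plan.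
- Weak points: C7 of A4 is an sp3 centre bearing isopropenyl. The double bond must be moved into the exocyclic position and one particular methyl (the one cis to C6) oxidised to the aldehyde, with no stereochemical handle. C6 carries one carbon and needs a two‑carbon extension.
- Comparison: the chosen plan builds the enal geometry and the full C6 arm directly. Its price is a C5–C10 closure that rests on conformational control, not on a stereospecific shift.

Key step: step 8

Assumption: with (R)-DTBM-SEGPHOS the rhodium catalyst is taken to deliver the alkynyl group to the enone face that gives the (S) propargylic centre of 8; if the sense is the opposite, the (S)-ligand is used.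

Assumption: 8 and 9 are carried as mixtures of epimers at the ring carbon next to the carbonyl, and 18 and 19 as mixtures at the brominated carbon; these centres are planar again before C5 is set in step 10.

Remark: the descriptor of C6 changes from S (8, 9) to R (10 onwards, except 16), and that of C5 from R (21–26, except 23) to S (27 onwards), only because CIP priorities change; the spatial arrangement is the same throughout.

## Route

Step 1
Reactants: 1 butane-1,4-diol
Product: 2 4-hydroxybutyl pivalate (4-hydroxybutyl 2,2-dimethylpropanoate)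
Conditions: PivCl (0.3 equiv), pyridine, CH2Cl2, 0 °C (diol in excess)
Reagents that add atoms: pivaloyl chloride, CC(C)(C)C(=O)Cl
Why: Acylation of a symmetric diol used in excess gives mainly the monoester; the pivalate survives the basic and organometallic steps ahead and is later removed by the hydride that reduces the methyl ester.

Step 2
Reactants: 2 4-hydroxybutyl pivalate
Product: 3 4-oxobutyl pivalate
Conditions: TEMPO (10 mol%), PhI(OAc)2, CH2Cl2, rt
Reagents that add atoms: none
Why: TEMPO-catalysed oxidation of a primary alcohol stops at the aldehyde and leaves the ester untouched.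

Step 3
Reactants: 3 4-oxobutyl pivalate; 4 4-(cyclopent-1-en-1-yl)morpholine
Product: 6 (4E)-4-(2-oxocyclopentylidene)butyl pivalate, via dienamine 5 (not isolated)
Conditions: toluene, reflux (Dean–Stark); then AcOH/NaOAc, H2O, rt
Reagents that add atoms: water, O
Why: Enamine aldol condensation: the cyclopentanone enamine adds to the aldehyde, water is lost to give the cross-conjugated dienamine 5, and buffered hydrolysis releases the enone without moving the double bond into the ring; the E isomer (chain anti to the carbonyl) is the thermodynamic product.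

Step 4
Reactants: 6 (4E)-4-(2-oxocyclopentylidene)butyl pivalate; 7 ethynyltri(propan-2-yl)silane
Product: 8 (4S)-4-(2-oxocyclopentyl)-6-(triisopropylsilyl)hex-5-yn-1-yl pivalate (both epimers at the ring carbon)
Conditions: [Rh(OAc)(C2H4)2]2 (2.5 mol%), (R)-DTBM-SEGPHOS (6 mol%), 1,4-dioxane, 80 °C
Reagents that add atoms: none
Why: Rhodium-catalysed asymmetric conjugate alkynylation of an enone with a bulky silylacetylene: the alkynylrhodium species adds to the β-carbon (C6) and the rhodium enolate is protonated by the next alkyne, so the chiral bisphosphine sets C6 by choosing the enone face. The bulky silyl group and ligand suppress alkyne dimerisation; the locked s-cis enone suits the oxa-π-allyl intermediate, and its α-branch is the untested element.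

Step 5
Reactants: 8 (4S)-4-(2-oxocyclopentyl)-6-(triisopropylsilyl)hex-5-yn-1-yl pivalate
Product: 9 (4S)-4-(2-oxocyclopentyl)hex-5-yn-1-yl pivalate (both epimers at the ring carbon)
Conditions: TBAF (1.1 equiv), AcOH (1.1 equiv), THF, 0 °C to rt
Reagents that add atoms: none
Why: Fluoride-induced protodesilylation of the alkynylsilane; acetic acid limits base-mediated isomerisation of the alkynyl ketone, and the pivalate is inert to fluoride, which is why no silyl ether is used on the C6 arm.

Step 6
Reactants: 9 (4S)-4-(2-oxocyclopentyl)hex-5-yn-1-yl pivalate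
Product: 10 (4R)-4-[2-(tert-butyldimethylsilyloxy)cyclopent-1-en-1-yl]hex-5-yn-1-yl pivalate
Conditions: TBSCl, NaI, Et3N, MeCN, 40 °C
Reagents that add atoms: tert-butyldimethylsilyl chloride, CC(C)(C)[Si](C)(C)Cl
Why: Thermodynamic silyl enol ether formation (silyl iodide made in situ, equilibrating amine conditions) favours the tetrasubstituted C1=C5 enol ether, which protects the ketone and marks C5 as the later nucleophile. Both epimers of 9 converge, and the minor C1=C2 isomer is removed by chromatography and recycled by hydrolysis.

Step 7
Reactants: 10 (4R)-4-[2-(tert-butyldimethylsilyloxy)cyclopent-1-en-1-yl]hex-5-yn-1-yl pivalate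
Product: 12 methyl (4R)-4-[2-(tert-butyldimethylsilyloxy)cyclopent-1-en-1-yl]-7-(pivaloyloxy)hept-2-ynoate, via lithium acetylide 11 (not isolated)
Conditions: LiN(i-Pr)2 (1.05 equiv), THF, −78 °C; then added to ClCO2Me (3 equiv), THF, −78 °C
Reagents that add atoms: methyl chloroformate, COC(=O)Cl
Why: Deprotonation of the terminal alkyne and C-acylation of the acetylide; inverse addition into excess chloroformate keeps the acetylide away from the product, whose C6–H is propargylic and allylic and could otherwise be removed with loss of configuration.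

Step 8
Reactants: 12 methyl (4R)-4-[2-(tert-butyldimethylsilyloxy)cyclopent-1-en-1-yl]-7-(pivaloyloxy)hept-2-ynoate; 13 2-(2-bromoethyl)-2-methyl-1,3-dioxolane
Product: 17 methyl (2Z,4R)-4-[2-(tert-butyldimethylsilyloxy)cyclopent-1-en-1-yl]-2-methyl-3-[2-(2-methyl-1,3-dioxolan-2-yl)ethyl]-7-(pivaloyloxy)hept-2-enoate, via Grignard reagent 14 (not isolated), via alkylcopper reagent 15 (not isolated), via alkenylcopper adduct 16 (not isolated)
Conditions: 13, Mg, THF, 30 °C; CuBr·SMe2 (1 equiv per 14), THF, −45 °C; 12, −78 °C; then HMPA, MeI (excess), −78 to −30 °C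
Reagents that add atoms: iodomethane, CI
Why: The alkylcopper reagent 15 (from 14 and CuBr·SMe2 in a one-to-one ratio, so that no free Grignard reagent remains) forms a π-complex with the alkynoate and transfers C8 to the β-carbon C7 while copper goes to Cα on the same side, giving alkenylcopper 16. Methylation of 16 by iodomethane in the presence of HMPA occurs at Cα with retention, so C8 and the new methyl end up cis and C6 ends up cis to the ester, the future formyl group. The closest known reaction type is the syn-carbocupration of 2-alkynoates with in situ alkylation of the 1-(alkoxycarbonyl)alkenylcopper intermediate. No ring closes and no stereocentre is created; the step fixes the geometry of the tetrasubstituted alkene and brings in every remaining carbon of ring B. Regioselectivity comes from the ester, which polarises the triple bond so that carbon adds only at C7. Stereoselectivity requires that the kinetic syn adduct be trapped before it equilibrates through the copper allenoate, hence addition at −78 °C and methylation below −30 °C. Chemoselectivity rests on the low basicity and low carbonyl reactivity of alkylcopper reagents, which leave the pivalate, the silyl enol ether, the dioxolane and the acidic C6–H alone.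

Step 9
Reactants: 17 methyl (2Z,4R)-4-[2-(tert-butyldimethylsilyloxy)cyclopent-1-en-1-yl]-2-methyl-3-[2-(2-methyl-1,3-dioxolan-2-yl)ethyl]-7-(pivaloyloxy)hept-2-enoate
Product: 19 methyl (2Z,4R)-4-(1-bromo-2-oxocyclopentyl)-2-methyl-3-(3-oxobutyl)-7-(pivaloyloxy)hept-2-enoate (both configurations at the brominated carbon), via bromo ketal 18 (not isolated)
Conditions: NBS, NaHCO3, THF, −78 to 0 °C; then 1 M HCl, acetone, rt
Reagents that add atoms: N-bromosuccinimide, O=C1CCC(=O)N1Br; water, O
Why: Electrophilic bromination of the silyl enol ether puts bromine only at C5 (regiospecific α-halogenation), and aqueous acid then hydrolyses the dioxolane to the methyl ketone. The tertiary α-bromo ketone tolerates dilute acid, and the configuration at C5 is irrelevant because the centre becomes planar in the next step.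

Step 10
Reactants: 19 methyl (2Z,4R)-4-(1-bromo-2-oxocyclopentyl)-2-methyl-3-(3-oxobutyl)-7-(pivaloyloxy)hept-2-enoate
Product: 21 methyl (2Z)-2-[(5R,6R,10S)-10-hydroxy-10-methyl-1-oxo-6-[3-(pivaloyloxy)propyl]spiro[4.5]decan-7-ylidene]propanoate, via samarium enolate 20 (not isolated)
Conditions: SmI2 (2.2 equiv), THF, −78 °C; aq. NH4Cl, −78 °C
Reagents that add atoms: none
Why: Samarium Reformatsky-type aldol: SmI2 reduces the C5–Br bond to enolate 20, formed only at C5 and under neutral conditions, which adds to the C10 ketone through a closed chair-like transition state to form the C5–C10 bond (6-enolexo-exo-trig closure of ring B). With the C6 chain axial (to avoid A1,3 strain with the ester on Cα), the C10 methyl equatorial and the ketone oxygen bridged to the enolate oxygen by trivalent samarium, C1, the C6 chain and the C10 hydroxyl come out on the same face of ring B, as required. The aldolate has no hydrogen at C5 and cannot dehydrate, and the cold quench forestalls retro-aldol cleavage.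

Step 11
Reactants: 21 methyl (2Z)-2-[(5R,6R,10S)-10-hydroxy-10-methyl-1-oxo-6-[3-(pivaloyloxy)propyl]spiro[4.5]decan-7-ylidene]propanoate
Product: 22 methyl (2Z)-2-[(5R,6R,10S)-10-methyl-1-oxo-6-[3-(pivaloyloxy)propyl]-10-(trimethylsilyloxy)spiro[4.5]decan-7-ylidene]propanoate
Conditions: 1-(trimethylsilyl)imidazole, CH2Cl2, rt
Reagents that add atoms: 1-(trimethylsilyl)imidazole, C[Si](C)(C)n1ccnc1
Why: Silylation of the tertiary alcohol with a neutral silyl donor; the silyl ether blocks retro-aldol cleavage of the β-hydroxy ketone under the base of the next step, and the reagent does not enolise the ketone.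

Step 12
Reactants: 22 methyl (2Z)-2-[(5R,6R,10S)-10-methyl-1-oxo-6-[3-(pivaloyloxy)propyl]-10-(trimethylsilyloxy)spiro[4.5]decan-7-ylidene]propanoate
Product: 24 methyl (2Z)-2-[(5R,6R,10S)-10-methyl-6-[3-(pivaloyloxy)propyl]-1-(trifluoromethanesulfonyloxy)-10-(trimethylsilyloxy)spiro[4.5]dec-1-en-7-ylidene]propanoate, via potassium enolate 23 (not isolated)
Conditions: KN(SiMe3)2 (1.1 equiv), THF, −78 °C; PhNTf2, −78 to 0 °C
Reagents that add atoms: N-phenylbis(trifluoromethanesulfonimide), O=S(=O)(N(c1ccccc1)S(=O)(=O)C(F)(F)F)C(F)(F)F
Why: Kinetic enolate formation and O-triflation: C5 is quaternary, so C2 is the only enolisable position and the C1=C2 enol triflate forms regiospecifically; the hindered conjugated ester and the pivalate survive one equivalent of a bulky amide base at −78 °C.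

Step 13
Reactants: 24 methyl (2Z)-2-[(5R,6R,10S)-10-methyl-6-[3-(pivaloyloxy)propyl]-1-(trifluoromethanesulfonyloxy)-10-(trimethylsilyloxy)spiro[4.5]dec-1-en-7-ylidene]propanoate
Product: 26 methyl (2Z)-2-[(5R,6R,10S)-10-hydroxy-10-methyl-6-[3-(pivaloyloxy)propyl]spiro[4.5]dec-1-en-7-ylidene]propanoate, via silyl ether 25 (not isolated)
Conditions: Pd(OAc)2 (5 mol%), PPh3, HCO2H, Bu3N, DMF, 60 °C; then 1 M HCl, THF, 0 °C
Reagents that add atoms: none
Why: Palladium-catalysed reduction of the enol triflate by formate (oxidative addition, formate exchange, decarboxylation, reductive elimination) gives the C1=C2 alkene; dilute acid in the work-up removes the trimethylsilyl group and frees the homoallylic C10 hydroxyl.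

Step 14
Reactants: 26 methyl (2Z)-2-[(5R,6R,10S)-10-hydroxy-10-methyl-6-[3-(pivaloyloxy)propyl]spiro[4.5]dec-1-en-7-ylidene]propanoate
Product: 27 methyl (2Z)-2-[(1R,2S,5S,6R,10S)-1,2-epoxy-10-hydroxy-10-methyl-6-[3-(pivaloyloxy)propyl]spiro[4.5]decan-7-ylidene]propanoate
Conditions: VO(acac)2 (5 mol%), t-BuOOH, CH2Cl2, 0 °C to rt
Reagents that add atoms: tert-butyl hydroperoxide, CC(C)(C)OO
Why: Hydroxyl-directed epoxidation: the vanadium alkoxide of the homoallylic C10 hydroxyl delivers oxygen to the face of the C1=C2 alkene on which C10 lies, which sets C1; the electron-poor tetrasubstituted acrylate is not epoxidised.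

Step 15
Reactants: 28 6-methylhept-5-en-2-one
Product: 30 6-methylhepta-1,5-dien-2-yl trifluoromethanesulfonate, via lithium enolate 29 (not isolated)
Conditions: LiN(i-Pr)2, THF, −78 °C; PhNTf2, −78 to 0 °C
Reagents that add atoms: N-phenylbis(trifluoromethanesulfonimide), O=S(=O)(N(c1ccccc1)S(=O)(=O)C(F)(F)F)C(F)(F)F
Why: Kinetic deprotonation of the methyl ketone on the methyl side and O-sulfonylation of enolate 29 give the 1-alken-2-yl triflate; the trisubstituted alkene is unaffected.

Step 16
Reactants: 31 2-[(E)-2-bromoethenyl]-6-methyl-1,3,6,2-dioxazaborocane-4,8-dione; 32 prop-2-yn-1-ol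
Product: 33 2-[(1E)-5-hydroxypent-1-en-3-yn-1-yl]-6-methyl-1,3,6,2-dioxazaborocane-4,8-dione
Conditions: PdCl2(PPh3)2 (5 mol%), CuI (10 mol%), piperidine, THF, rt
Reagents that add atoms: none
Why: Sonogashira coupling at the C–Br bond; the MIDA-protected boron does not transmetalate under anhydrous conditions, the E geometry is retained and the free hydroxyl is tolerated.

Step 17
Reactants: 30 6-methylhepta-1,5-dien-2-yl trifluoromethanesulfonate; 33 2-[(1E)-5-hydroxypent-1-en-3-yn-1-yl]-6-methyl-1,3,6,2-dioxazaborocane-4,8-dione
Product: 34 (4E)-10-methyl-6-methylideneundeca-4,9-dien-2-yn-1-ol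
Conditions: Pd(OAc)2 (5 mol%), SPhos (10 mol%), K3PO4, dioxane/H2O, 60 °C
Reagents that add atoms: none
Why: Suzuki–Miyaura coupling: aqueous phosphate slowly releases the sensitive enynylboronic acid from its MIDA ester and couples it with the alkenyl triflate with retention of geometry, forming the 2-substituted (E)-diene.

Step 18
Reactants: 34 (4E)-10-methyl-6-methylideneundeca-4,9-dien-2-yn-1-ol
Product: 36 (2Z,4E)-2-iodo-10-methyl-6-methylideneundeca-2,4,9-trien-1-ol, via alkenylstannane 35 (not isolated)
Conditions: [Cp*RuCl]4 (2.5 mol%), Bu3SnH, CH2Cl2, rt; then I2, 0 °C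
Reagents that add atoms: iodine, II
Why: Ruthenium-catalysed hydroxyl-directed trans-hydrostannation of the propargylic alcohol puts tin on the carbon next to CH2OH and hydrogen on the opposite side of the new alkene, so tin is cis to the diene chain. Iododestannylation with retention gives the (Z)-iodide, the geometry needed for the side chain.

Step 19
Reactants: 36 (2Z,4E)-2-iodo-10-methyl-6-methylideneundeca-2,4,9-trien-1-ol
Product: 37 tert-butyl{[(2Z,4E)-2-iodo-10-methyl-6-methylideneundeca-2,4,9-trien-1-yl]oxy}dimethylsilane
Conditions: TBSCl, imidazole, CH2Cl2, 0 °C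
Reagents that add atoms: tert-butyldimethylsilyl chloride, CC(C)(C)[Si](C)(C)Cl
Why: Silylation of the primary allylic alcohol; the ether survives the organometallic coupling and the hydride reduction and masks this alcohol while the other allylic alcohol is oxidised.

Step 20
Reactants: 27 methyl (2Z)-2-[(1R,2S,5S,6R,10S)-1,2-epoxy-10-hydroxy-10-methyl-6-[3-(pivaloyloxy)propyl]spiro[4.5]decan-7-ylidene]propanoate; 37 tert-butyl{[(2Z,4E)-2-iodo-10-methyl-6-methylideneundeca-2,4,9-trien-1-yl]oxy}dimethylsilane
Product: 41 methyl (2Z)-2-[(1S,2S,5S,6R,10S)-2-[(2E,4E)-1-(tert-butyldimethylsilyloxy)-10-methyl-6-methylideneundeca-2,4,9-trien-2-yl]-1,10-dihydroxy-10-methyl-6-[3-(pivaloyloxy)propyl]spiro[4.5]decan-7-ylidene]propanoate, via alkenyllithium 38 (not isolated), via alkenylmagnesium bromide 39 (not isolated), via magnesium alkoxide 40 (not isolated)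
Conditions: 37, t-BuLi (2 equiv), Et2O, −78 °C; MgBr2·OEt2, −78 to −40 °C; 27 pretreated with MeMgBr (1 equiv), THF, −78 °C; CuI (15 mol%), −40 to 0 °C
Reagents that add atoms: none
Why: Copper-catalysed SN2 opening of the epoxide by an alkenyl Grignard reagent: iodine–lithium exchange and transmetalation give 39 with retention of alkene geometry, and the hydroxyl of 27 is masked as alkoxide 40. The nucleophile attacks C2 because C1 is neopentyl, and inversion at C2 places the side chain trans to the C1 hydroxyl, completing C1 and C2.

Step 21
Reactants: 41 methyl (2Z)-2-[(1S,2S,5S,6R,10S)-2-[(2E,4E)-1-(tert-butyldimethylsilyloxy)-10-methyl-6-methylideneundeca-2,4,9-trien-2-yl]-1,10-dihydroxy-10-methyl-6-[3-(pivaloyloxy)propyl]spiro[4.5]decan-7-ylidene]propanoate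
Product: 42 (1S,2S,5S,6R,10S)-2-[(2E,4E)-1-(tert-butyldimethylsilyloxy)-10-methyl-6-methylideneundeca-2,4,9-trien-2-yl]-6-(3-hydroxypropyl)-7-[(2Z)-1-hydroxypropan-2-ylidene]-10-methylspiro[4.5]decane-1,10-diol
Conditions: i-Bu2AlH (excess), CH2Cl2, −78 to 0 °C; aq. potassium sodium tartrate
Reagents that add atoms: none
Why: Aluminium hydride reduction turns the methyl ester into the allylic alcohol and cleaves the pivalate in the same operation; the alkenes, the silyl ether and the free hydroxyls (as aluminium alkoxides) are unaffected.

Step 22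
Reactants: 42 (1S,2S,5S,6R,10S)-2-[(2E,4E)-1-(tert-butyldimethylsilyloxy)-10-methyl-6-methylideneundeca-2,4,9-trien-2-yl]-6-(3-hydroxypropyl)-7-[(2Z)-1-hydroxypropan-2-ylidene]-10-methylspiro[4.5]decane-1,10-diol
Product: 43 (2Z)-2-[(1S,2S,5S,6R,10S)-2-[(2E,4E)-1-(tert-butyldimethylsilyloxy)-10-methyl-6-methylideneundeca-2,4,9-trien-2-yl]-1,10-dihydroxy-6-(3-hydroxypropyl)-10-methylspiro[4.5]decan-7-ylidene]propanal
Conditions: MnO2 (excess), CH2Cl2, rt
Reagents that add atoms: none
Why: MnO2 oxidises only the allylic primary alcohol; the saturated primary, secondary and tertiary hydroxyls are not touched and the other allylic alcohol is silylated. The neutral heterogeneous conditions preserve the geometry of the tetrasubstituted enal.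

Step 23
Reactants: 43 (2Z)-2-[(1S,2S,5S,6R,10S)-2-[(2E,4E)-1-(tert-butyldimethylsilyloxy)-10-methyl-6-methylideneundeca-2,4,9-trien-2-yl]-1,10-dihydroxy-6-(3-hydroxypropyl)-10-methylspiro[4.5]decan-7-ylidene]propanal
Product: 44 (2Z)-2-[(1S,2S,5S,6R,10S)-1,10-dihydroxy-2-[(2E,4E)-1-hydroxy-10-methyl-6-methylideneundeca-2,4,9-trien-2-yl]-6-(3-hydroxypropyl)-10-methylspiro[4.5]decan-7-ylidene]propanal
Conditions: HF·pyridine, pyridine, THF, 0 °C
Reagents that add atoms: none
Why: Fluoride cleavage of the primary silyl ether under buffered, weakly acidic conditions, which avoid both the basic fluoride that could deconjugate or isomerise the enal and the strong acid that could ionise the tertiary or allylic alcohols.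

## Compound list

1 | butane-1,4-diol | OCCCCO | starting material
2 | 4-hydroxybutyl pivalate | OCCCCOC(=O)C(C)(C)C | intermediate
3 | 4-oxobutyl pivalate | O=CCCCOC(=O)C(C)(C)C | intermediate
4 | 4-(cyclopent-1-en-1-yl)morpholine | C1=C(CCC1)N1CCOCC1 | starting material
5 | 4-[(5E)-5-[4-(pivaloyloxy)butylidene]cyclopent-1-en-1-yl]morpholine (dienamine) | CC(C)(C)C(=O)OCCC/C=C1\CCC=C1N1CCOCC1 | intermediate (not isolated)
6 | (4E)-4-(2-oxocyclopentylidene)butyl pivalate | O=C1CCC/C1=C\CCCOC(=O)C(C)(C)C | intermediate
7 | ethynyltri(propan-2-yl)silane | C#C[Si](C(C)C)(C(C)C)C(C)C | starting material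
8 | (4S)-4-(2-oxocyclopentyl)-6-(triisopropylsilyl)hex-5-yn-1-yl pivalate, both epimers at the ring carbon | O=C1CCCC1[C@H](CCCOC(=O)C(C)(C)C)C#C[Si](C(C)C)(C(C)C)C(C)C | intermediate
9 | (4S)-4-(2-oxocyclopentyl)hex-5-yn-1-yl pivalate, both epimers at the ring carbon | O=C1CCCC1[C@H](CCCOC(=O)C(C)(C)C)C#C | intermediate
10 | (4R)-4-[2-(tert-butyldimethylsilyloxy)cyclopent-1-en-1-yl]hex-5-yn-1-yl pivalate | CC(C)(C)[Si](C)(C)OC1=C(CCC1)[C@H](CCCOC(=O)C(C)(C)C)C#C | intermediate
11 | lithium acetylide of 10 | CC(C)(C)[Si](C)(C)OC1=C(CCC1)[C@H](CCCOC(=O)C(C)(C)C)C#C[Li] | intermediate (not isolated)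
12 | methyl (4R)-4-[2-(tert-butyldimethylsilyloxy)cyclopent-1-en-1-yl]-7-(pivaloyloxy)hept-2-ynoate | COC(=O)C#C[C@@H](CCCOC(=O)C(C)(C)C)C1=C(O[Si](C)(C)C(C)(C)C)CCC1 | intermediate
13 | 2-(2-bromoethyl)-2-methyl-1,3-dioxolane | CC1(CCBr)OCCO1 | starting material
14 | [2-(2-methyl-1,3-dioxolan-2-yl)ethyl]magnesium bromide | CC1(CC[Mg]Br)OCCO1 | intermediate (not isolated)
15 | [2-(2-methyl-1,3-dioxolan-2-yl)ethyl]copper (as its MgBr2·SMe2 complex) | CC1(CC[Cu])OCCO1 | intermediate (not isolated)
16 | alkenylcopper syn adduct of 15 and 12 (copper on Cα, cis to the dioxolanylethyl chain; ester cis to C6) | COC(=O)/C([Cu])=C(/CCC1(C)OCCO1)[C@@H](CCCOC(=O)C(C)(C)C)C2=C(O[Si](C)(C)C(C)(C)C)CCC2 | intermediate (not isolated)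
17 | methyl (2Z,4R)-4-[2-(tert-butyldimethylsilyloxy)cyclopent-1-en-1-yl]-2-methyl-3-[2-(2-methyl-1,3-dioxolan-2-yl)ethyl]-7-(pivaloyloxy)hept-2-enoate | COC(=O)/C(C)=C(/CCC1(C)OCCO1)[C@@H](CCCOC(=O)C(C)(C)C)C2=C(O[Si](C)(C)C(C)(C)C)CCC2 | intermediate
18 | methyl (2Z,4R)-4-(1-bromo-2-oxocyclopentyl)-2-methyl-3-[2-(2-methyl-1,3-dioxolan-2-yl)ethyl]-7-(pivaloyloxy)hept-2-enoate, both configurations at the brominated carbon | COC(=O)/C(C)=C(/CCC1(C)OCCO1)[C@@H](CCCOC(=O)C(C)(C)C)C2(Br)CCCC2=O | intermediate (not isolated)
19 | methyl (2Z,4R)-4-(1-bromo-2-oxocyclopentyl)-2-methyl-3-(3-oxobutyl)-7-(pivaloyloxy)hept-2-enoate, both configurations at the brominated carbon | COC(=O)/C(C)=C(/CCC(C)=O)[C@@H](CCCOC(=O)C(C)(C)C)C1(Br)CCCC1=O | intermediate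
20 | diiodosamarium enolate of debrominated 19 (C1–O–SmI2, C1=C5) | COC(=O)/C(C)=C(/CCC(C)=O)[C@@H](CCCOC(=O)C(C)(C)C)C1=C(O[Sm](I)I)CCC1 | intermediate (not isolated)
21 | methyl (2Z)-2-[(5R,6R,10S)-10-hydroxy-10-methyl-1-oxo-6-[3-(pivaloyloxy)propyl]spiro[4.5]decan-7-ylidene]propanoate | O=C1CCC[C@]12[C@H](CCCOC(=O)C(C)(C)C)/C(=C(/C)C(=O)OC)CC[C@]2(C)O | intermediate
22 | methyl (2Z)-2-[(5R,6R,10S)-10-methyl-1-oxo-6-[3-(pivaloyloxy)propyl]-10-(trimethylsilyloxy)spiro[4.5]decan-7-ylidene]propanoate | O=C1CCC[C@]12[C@H](CCCOC(=O)C(C)(C)C)/C(=C(/C)C(=O)OC)CC[C@]2(C)O[Si](C)(C)C | intermediate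
23 | potassium enolate of 22 (C1–OK, C1=C2) | [K+].[O-]C1=CCC[C@]12[C@H](CCCOC(=O)C(C)(C)C)/C(=C(/C)C(=O)OC)CC[C@]2(C)O[Si](C)(C)C | intermediate (not isolated)
24 | methyl (2Z)-2-[(5R,6R,10S)-10-methyl-6-[3-(pivaloyloxy)propyl]-1-(trifluoromethanesulfonyloxy)-10-(trimethylsilyloxy)spiro[4.5]dec-1-en-7-ylidene]propanoate | FC(F)(F)S(=O)(=O)OC1=CCC[C@]12[C@H](CCCOC(=O)C(C)(C)C)/C(=C(/C)C(=O)OC)CC[C@]2(C)O[Si](C)(C)C | intermediate
25 | methyl (2Z)-2-[(5R,6R,10S)-10-methyl-6-[3-(pivaloyloxy)propyl]-10-(trimethylsilyloxy)spiro[4.5]dec-1-en-7-ylidene]propanoate | C1=CCC[C@]12[C@H](CCCOC(=O)C(C)(C)C)/C(=C(/C)C(=O)OC)CC[C@]2(C)O[Si](C)(C)C | intermediate (not isolated)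
26 | methyl (2Z)-2-[(5R,6R,10S)-10-hydroxy-10-methyl-6-[3-(pivaloyloxy)propyl]spiro[4.5]dec-1-en-7-ylidene]propanoate | C1=CCC[C@]12[C@H](CCCOC(=O)C(C)(C)C)/C(=C(/C)C(=O)OC)CC[C@]2(C)O | intermediate
27 | methyl (2Z)-2-[(1R,2S,5S,6R,10S)-1,2-epoxy-10-hydroxy-10-methyl-6-[3-(pivaloyloxy)propyl]spiro[4.5]decan-7-ylidene]propanoate (epoxide oxygen on the ring A face bearing C10) | O1[C@H]2CC[C@]3([C@H](CCCOC(=O)C(C)(C)C)/C(=C(/C)C(=O)OC)CC[C@]3(C)O)[C@@H]12 | intermediate
28 | 6-methylhept-5-en-2-one | CC(=O)CCC=C(C)C | starting material
29 | lithium 6-methylhepta-1,5-dien-2-olate | [Li]OC(=C)CCC=C(C)C | intermediate (not isolated)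
30 | 6-methylhepta-1,5-dien-2-yl trifluoromethanesulfonate | C=C(OS(=O)(=O)C(F)(F)F)CCC=C(C)C | intermediate
31 | 2-[(E)-2-bromoethenyl]-6-methyl-1,3,6,2-dioxazaborocane-4,8-dione | CN1CC(=O)OB(/C=C/Br)OC(=O)C1 | starting material
32 | prop-2-yn-1-ol | OCC#C | starting material
33 | 2-[(1E)-5-hydroxypent-1-en-3-yn-1-yl]-6-methyl-1,3,6,2-dioxazaborocane-4,8-dione | CN1CC(=O)OB(/C=C/C#CCO)OC(=O)C1 | intermediate
34 | (4E)-10-methyl-6-methylideneundeca-4,9-dien-2-yn-1-ol | CC(C)=CCCC(=C)/C=C/C#CCO | intermediate
35 | (2Z,4E)-10-methyl-6-methylidene-2-(tributylstannyl)undeca-2,4,9-trien-1-ol | CC(C)=CCCC(=C)/C=C/C=C(/CO)[Sn](CCCC)(CCCC)CCCC | intermediate (not isolated)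
36 | (2Z,4E)-2-iodo-10-methyl-6-methylideneundeca-2,4,9-trien-1-ol | CC(C)=CCCC(=C)/C=C/C=C(/CO)I | intermediate
37 | tert-butyl{[(2Z,4E)-2-iodo-10-methyl-6-methylideneundeca-2,4,9-trien-1-yl]oxy}dimethylsilane | CC(C)=CCCC(=C)/C=C/C=C(/CO[Si](C)(C)C(C)(C)C)I | intermediate
38 | alkenyllithium from 37 (lithium in place of iodine, geometry retained) | CC(C)=CCCC(=C)/C=C/C=C(/CO[Si](C)(C)C(C)(C)C)[Li] | intermediate (not isolated)
39 | alkenylmagnesium bromide from 38 (geometry retained) | CC(C)=CCCC(=C)/C=C/C=C(/CO[Si](C)(C)C(C)(C)C)[Mg]Br | intermediate (not isolated)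
40 | bromomagnesium C10 alkoxide of 27 | O1[C@H]2CC[C@]3([C@H](CCCOC(=O)C(C)(C)C)/C(=C(/C)C(=O)OC)CC[C@]3(C)O[Mg]Br)[C@@H]12 | intermediate (not isolated)
41 | methyl (2Z)-2-[(1S,2S,5S,6R,10S)-2-[(2E,4E)-1-(tert-butyldimethylsilyloxy)-10-methyl-6-methylideneundeca-2,4,9-trien-2-yl]-1,10-dihydroxy-10-methyl-6-[3-(pivaloyloxy)propyl]spiro[4.5]decan-7-ylidene]propanoate | C=C(/C=C/C=C(/CO[Si](C)(C)C(C)(C)C)[C@@H]1CC[C@]2([C@H](CCCOC(=O)C(C)(C)C)/C(=C(/C)C(=O)OC)CC[C@]2(C)O)[C@H]1O)CCC=C(C)C | intermediate
42 | (1S,2S,5S,6R,10S)-2-[(2E,4E)-1-(tert-butyldimethylsilyloxy)-10-methyl-6-methylideneundeca-2,4,9-trien-2-yl]-6-(3-hydroxypropyl)-7-[(2Z)-1-hydroxypropan-2-ylidene]-10-methylspiro[4.5]decane-1,10-diol | C=C(/C=C/C=C(/CO[Si](C)(C)C(C)(C)C)[C@@H]1CC[C@]2([C@H](CCCO)/C(=C(/C)CO)CC[C@]2(C)O)[C@H]1O)CCC=C(C)C | intermediate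
43 | (2Z)-2-[(1S,2S,5S,6R,10S)-2-[(2E,4E)-1-(tert-butyldimethylsilyloxy)-10-methyl-6-methylideneundeca-2,4,9-trien-2-yl]-1,10-dihydroxy-6-(3-hydroxypropyl)-10-methylspiro[4.5]decan-7-ylidene]propanal | C=C(/C=C/C=C(/CO[Si](C)(C)C(C)(C)C)[C@@H]1CC[C@]2([C@H](CCCO)/C(=C(/C)C=O)CC[C@]2(C)O)[C@H]1O)CCC=C(C)C | intermediate
44 | (2Z)-2-[(1S,2S,5S,6R,10S)-1,10-dihydroxy-2-[(2E,4E)-1-hydroxy-10-methyl-6-methylideneundeca-2,4,9-trien-2-yl]-6-(3-hydroxypropyl)-10-methylspiro[4.5]decan-7-ylidene]propanal (CNP0246965.1) | C=C(/C=C/C=C(/CO)[C@@H]1CC[C@]2([C@H](CCCO)/C(=C(/C)C=O)CC[C@]2(C)O)[C@H]1O)CCC=C(C)C | target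

## Step count and risks

Total step count: 23. Longest linear sequence: 18 steps (steps 1–14 and 20–23); the side-chain branch (steps 15–19, with step 16 as a one-step feeder) joins at step 20.

**Step 8 (key step).** The most likely failure is loss of alkene geometry: methylation of alkenylcopper 16 needs warming in HMPA, and in that window 16 can equilibrate through its copper allenoate. Slow addition next to the branched C6 would make this worse by forcing higher temperatures. Fallback: starting from 12, the carbocupration is run as before but 16 is quenched with I2 at −78 °C, where trapping is fast, to give the α-iodo enoate F1. A separate Negishi methylation of F1 (Pd(PPh3)4, Me2Zn, THF) then forms the Cα–CH3 bond with retention and returns to 17.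

**Step 4.** Insertion of the α-branched exocyclic enone into the alkynylrhodium species may be slow, so that alkyne dimerisation takes over, or the enone faces may be poorly distinguished. Fallback: starting from 6, a binaphthol-catalysed conjugate alkynylation with diisopropyl [(triisopropylsilyl)ethynyl]boronate F2 (made from 7 by lithiation and borylation). This boron-based addition goes through a closed six-membered transition state that requires an s-cis enone, which is exactly what 6 offers; the 3,3′-diiodobinaphthol enantiomer is chosen to give the same (S) centre. It returns to 8.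

**Step 10.** Three things can go wrong:
- protonation of the samarium enolate before it cyclises;
- closure through the less favourable chair, giving the C5/C10 epimer;
- attack of the enolate on the cis ester (five-membered acylation) instead of the ketone.

Fallback: starting from 17, a Mukaiyama-type closure with TiCl4 (CH2Cl2, −78 °C), in which the silyl enol ether attacks the oxocarbenium ion formed from the dioxolane. No free methyl ketone is present, so the competing fused aldol mode cannot occur. This gives the 2-hydroxyethyl ether F3. Its primary alcohol is converted into the 2-iodoethyl ether F4 (I2, PPh3, imidazole), and zinc-induced reductive fragmentation (Zn, EtOH) releases the tertiary alcohol, returning to 21. The open transition state makes the C10 configuration less predictable, which is why this is not the first choice.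

**Step 20.** The α-branched alkenyl nucleophile may open the hindered epoxide too slowly, so that attack on the pivalate or Lewis-acid-induced rearrangement of the epoxide next to the quaternary centre competes. Fallback: starting from 27, regioselective opening with MgI2 (Et2O, 0 °C) at C2 gives the trans-iodohydrin F5. A nickel-catalysed reductive cross-electrophile coupling of F5 with 37 (NiBr2(dme), 4,4′-di-tert-butyl-2,2′-bipyridine, Zn, DMA) forms the C2–alkenyl bond through a C2 radical, which should be captured anti to the C1 oxygen. It returns to 41.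

## Further compounds

F1 | step 8 | methyl (2E,4S)-4-[2-(tert-butyldimethylsilyloxy)cyclopent-1-en-1-yl]-2-iodo-3-[2-(2-methyl-1,3-dioxolan-2-yl)ethyl]-7-(pivaloyloxy)hept-2-enoate | COC(=O)/C(I)=C(/CCC1(C)OCCO1)[C@@H](CCCOC(=O)C(C)(C)C)C2=C(O[Si](C)(C)C(C)(C)C)CCC2
F2 | step 4 | diisopropyl [(triisopropylsilyl)ethynyl]boronate | CC(C)OB(OC(C)C)C#C[Si](C(C)C)(C(C)C)C(C)C
F3 | step 10 | methyl (2Z)-2-[(5R,6R,10S)-10-(2-hydroxyethoxy)-10-methyl-1-oxo-6-[3-(pivaloyloxy)propyl]spiro[4.5]decan-7-ylidene]propanoate | O=C1CCC[C@]12[C@H](CCCOC(=O)C(C)(C)C)/C(=C(/C)C(=O)OC)CC[C@]2(C)OCCO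
F4 | step 10 | methyl (2Z)-2-[(5R,6R,10S)-10-(2-iodoethoxy)-10-methyl-1-oxo-6-[3-(pivaloyloxy)propyl]spiro[4.5]decan-7-ylidene]propanoate | O=C1CCC[C@]12[C@H](CCCOC(=O)C(C)(C)C)/C(=C(/C)C(=O)OC)CC[C@]2(C)OCCI
F5 | step 20 | methyl (2Z)-2-[(1R,2R,5S,6R,10S)-1,10-dihydroxy-2-iodo-10-methyl-6-[3-(pivaloyloxy)propyl]spiro[4.5]decan-7-ylidene]propanoate | I[C@@H]1CC[C@]2([C@H](CCCOC(=O)C(C)(C)C)/C(=C(/C)C(=O)OC)CC[C@]2(C)O)[C@H]1O
A1 | alternative 1 | 4-[(6R)-6-hydroxy-2-methylcyclohex-1-en-1-yl]butanenitrile oxide | [O-][N+]#CCCCC1=C(C)CCC[C@H]1O
A2 | alternative 1 | spiro-fused isoxazoline with ring A closed and the C6 hydroxyl retained | N1=C2CCC[C@]23[C@H](O)CCC[C@]3(C)O1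
A3 | alternative 2 | cyclobutane photoadduct with ring B closed (cyclobutane carbons C6, C7, C1′, C2′) | CC1(C)O[C@@]23CC[C@](C)(O[Si](CC)(CC)CC)[C@@]4(CCC[C@@H]4O[Si](C)(C)C(C)(C)C)[C@@H]2C[C@H]3C(=O)O1
A4 | alternative 3 | 10-hydroxy-10-methyl-7-isopropenyl-6-(tert-butyldimethylsilyloxymethyl)spiro[4.5]decan-1-one | C1CC[C@]2([C@H](CO[Si](C)(C)C(C)(C)C)[C@@H](C(C)=C)CC[C@]2(C)O)C1=O
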